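If each coupling frees one acid and that acid takes a second nucleophile, you pay two nucleophile for every electrophile. Here are the flasks, the earlier runs and the questions.

| setting | beta | zeta | south-east | west | south |
|---|---|---|---|---|---|
| electrophile | 5 mM | 5 mM | 5.0 mM | 5.0 mM | 5.0 mM |
| nucleophile | 1.4 equiv | 4 equiv | 1.10 equiv | 1.70 equiv | 2.50 equiv |
| remark | run made earlier | run made earlier |  |  |  |
| time |  |  | 2.5 min | 2.5 min | 2.5 min |

| run | time / min | electrophile / % | target / % |
|---|---|---|---|
| beta | 0.333 | 67.6 | 30.9 |
| beta | 0.833 | 48.4 | 43.2 |
| beta | 1.50 | 39.2 | 42.5 |
| beta | 2.50 | 33.9 | 37.2 |
| zeta | 0.667 | 11.0 | 76.1 |
| zeta | 1.33 | 2.4 | 70.5 |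
| zeta | 2.00 | 0.3 | 59.0 |
| zeta | 2.50 | 0.1 | 51.1 |

(each reading ± 0.5 percentage points)

- percent here means electrophile units held: one self-condensation product counts as two
- reactions considered so far: target -> over-reaction product; 2 electrophile -> self-condensation product; nucleophile + acid set free <-> protonated nucleophile; electrophile + nucleophile -> acid set free + target

1. part of the electrophile that has reacted at the end, south-east
2. part of the electrophile that has reacted at the end, west
3. part of the electrophile that has reacted at the end, south
4. what raising the equivalents of nucleophile from its lowest to its highest value here does to the part of the electrophile that has reacted (changes below 5 percentage points count as none) (it falls / no change / it rises)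

So define the stall point S: the equivalents of nucleophile charged divided by two, read as a share of the electrophile. At S, this count has used up the whole nucleophile charge, so where S lies under the whole electrophile charge the nucleophile is the limiting reagent. For south-east, S is 55.0%.

Now read the electrophile column of each earlier run. In beta, S is 70.0%. Its electrophile falls by 19 percentage points between the first two readings, but by 5.3 points between the last two. Beta has reacted 66.1% at its last reading, which is 94.4% of its S and still below it. That flattening is what a stall looks like.

In zeta, S is 200%, above the whole electrophile charge. Its column keeps falling, and 99.9% has reacted at the last reading.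

My own reckoning follows from these two rows. South-east should sit close under its S. West has S at 85.0% and should stay somewhat below that. South has S at 125%, so by this count it has no stall, like zeta.

The forecast gives 55%, 78% and 95%, and says it rises. Its ground is the same count: the acid “ties up a second nucleophile”.

The flasks give 53.6% for south-east, 77.3% for west and 94.7% for south. From south-east to south the answer on the trend is: it rises, by 41 points.

    target → over-reaction product (k = 0.00515 s⁻¹)
    2 electrophile → self-condensation product (k = 0.00452 L mol⁻¹ s⁻¹)
    nucleophile + acid set free ⇌ protonated nucleophile, settled at all times (K = 1.70 × 10⁶ L mol⁻¹)
    electrophile + nucleophile → acid set free + target (k = 4.03 L mol⁻¹ s⁻¹)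

South-east ends 1.4 points under its S, with 3.2% of its nucleophile free while 46% of its electrophile is left. South, charged with the equivalents of south-east, reaches 53.6% instead of 94.7%, so the difference in equivalents of nucleophile is the main reason for the rise. West, read on at 10.0 min, has its free nucleophile down to 0.65% of its charge and has reacted 85.1%, against its S of 85.0%.

(The readings were generated by integration with constants of no real substance; scatter was added.)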